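**Strategy.** The plan rests on opening the carbocycle of the hexahydrobenzofuran between C3a and the gem-dimethyl carbon C4. A palladium hydride-mediated reductive cyclisation of an acyclic 1,7-enyne makes this bond, turns an isopropenyl group into the quaternary C4 (its CH2 becomes the second methyl) and, by syn-hydropalladation, sets the C3=C3a alkene (exocyclic to the six-membered ring) with C2 cis to the C7a oxygen. It exploits that C4 bears two methyls and no hydrogen and that C3a is an alkene carbon. The precursor is a linear enynediol ester holding the C6, C7a and C2 carbinols; SN2 closure of the dihydrofuran and Wittig chain extension follow.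

Key step: step 6

Assumption: the facial sense of the three catalyst-controlled additions (steps 1, 3 and 5) is assigned from the accepted transition-state models; if a test reaction shows the opposite sense, the enantiomeric catalyst is used. From step 7 onwards all material is kept free of acid (base-washed silica, dark, argon), because C2 is a doubly allylic ether carbon.

Step 1
Reactants: 1 4-(trimethylsilyl)but-3-yn-2-one
Product: 2 (R)-4-methyl-6-(trimethylsilyl)hex-1-en-5-yn-4-ol
Conditions: allyldiisopropoxyborane (1.5 equiv), (S)-3,3'-dibromo-1,1'-bi-2-naphthol (15 mol%), PhCF3/PhMe 3:1, −35 °C; aqueous work-up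
Reagents that add atoms: allyldiisopropoxyborane, C=CCB(OC(C)C)OC(C)C
Why: Chiral-diol-catalysed allylboration of a ketone, in which the boronate exchanges an isopropoxy group for the binaphthol and delivers allyl through a closed six-membered transition state to the Re face of the ynone, should set the tertiary (R)-carbinol that becomes C7a.

Step 2
Reactants: 2 (R)-4-methyl-6-(trimethylsilyl)hex-1-en-5-yn-4-ol
Product: 3 (R)-3-hydroxy-3-methyl-5-(trimethylsilyl)pent-4-ynal
Conditions: O3, CH2Cl2, −78 °C; PPh3, −78 °C to rt; used crude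
Reagents that add atoms: ozone, [O-][O+]=O
Why: Ozonolysis with reductive work-up should cleave the only alkene, the silylalkyne reacting far more slowly, and leaves the stereocentre untouched.

Step 3
Reactants: 3 (R)-3-hydroxy-3-methyl-5-(trimethylsilyl)pent-4-ynal
Product: 5 (4R,6R)-2,6-dimethyloct-1-en-7-yne-4,6-diol, via silylalkyne diol 4 (not isolated)
Conditions: 2-methylallylboronic acid pinacol ester (1.3 equiv), (R)-3,3'-bis(2,4,6-triisopropylphenyl)-1,1'-binaphthyl-2,2'-diyl hydrogen phosphate (5 mol%), PhMe, −30 °C; then K2CO3 (0.3 equiv), MeOH, rt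
Reagents that add atoms: 2-methylallylboronic acid pinacol ester, CC(=C)CB1OC(C)(C)C(C)(C)O1
Why: Chiral phosphoric acid-catalysed allylboration should add the 2-methylallyl group through a chair transition state to the Re face of the aldehyde under catalyst control, setting the secondary (R)-carbinol that becomes C6, and K2CO3/MeOH then frees the diol from boron and cleaves the C–Si bond.

Step 4
Reactants: 5 (4R,6R)-2,6-dimethyloct-1-en-7-yne-4,6-diol
Product: 6 (4R,6R)-6-hydroxy-2,6-dimethyloct-1-en-7-yn-4-yl pivalate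
Conditions: PivCl (1.2 equiv), pyridine, DMAP (0.1 equiv), CH2Cl2, 0 °C to rt
Reagents that add atoms: pivaloyl chloride, CC(C)(C)C(=O)Cl
Why: Acylation with a hindered acid chloride should be selective for the secondary over the tertiary propargylic hydroxyl, and the pivalate later falls off during the ester reduction of step 8.

Step 5
Reactants: 6 (4R,6R)-6-hydroxy-2,6-dimethyloct-1-en-7-yn-4-yl pivalate; 7 ethyl (E)-3-methyl-4-oxobut-2-enoate
Product: 8 ethyl (2E,4R,7R,9R)-4,7-dihydroxy-3,7,11-trimethyl-9-(pivaloyloxy)dodeca-2,11-dien-5-ynoate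
Conditions: (S,S)-ProPhenol (20 mol%), Ph3PO (40 mol%), Me2Zn (3 equiv), PhMe, 0 °C; then 7 (1.5 equiv), 4 °C; aq. NH4Cl
Reagents that add atoms: none
Why: Zn–ProPhenol-catalysed asymmetric alkynylation of an aldehyde should deliver the alkynylzinc (the tertiary hydroxyl riding along as its zinc alkoxide) to the Si face of the enal in a 1,2-sense, setting the (4R) propargylic carbinol that, after inversion in step 7, becomes C2.

Step 6
Reactants: 8 ethyl (2E,4R,7R,9R)-4,7-dihydroxy-3,7,11-trimethyl-9-(pivaloyloxy)dodeca-2,11-dien-5-ynoate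
Product: 9 ethyl (2E,4S,5Z)-4-hydroxy-5-[(2R,4R)-2-hydroxy-2,6,6-trimethyl-4-(pivaloyloxy)cyclohexylidene]-3-methylpent-2-enoate
Conditions: Pd2(dba)3·CHCl3 (2.5 mol%), P(o-tol)3 (10 mol%), AcOH (2 equiv), Et3SiH (5 equiv), PhMe, 40 °C
Reagents that add atoms: none
Why: Zerovalent palladium and acetic acid give H–Pd–OAc, which adds syn across the alkyne with palladium on the carbon nearer the coordinated isopropenyl group; the vinylpalladium then inserts the 1,1-disubstituted alkene, and the resulting neopentyl-type alkylpalladium, which has no β-hydrogen, is cleaved by Et3SiH to the second methyl group. The closest known reaction type is the palladium hydride-mediated reductive cyclisation of 1,6- and 1,7-enynes, which is known to build gem-dimethyl quaternary carbons from 2-methylallyl units. The cyclohexane ring (C3a–C4 of the later benzofuran, ring C1–C6 of 9) is closed in the 6-exo-trig mode. No new stereocentre arises, since the new quaternary carbon carries two methyls, but the syn addition fixes the exocyclic alkene as Z, with the chain carbinol C4 cis to the ring carbon bearing the tertiary hydroxyl; the descriptor of C4 changes from R to S only because the alkyne has become an alkene. The step needs chemoselectivity for the 1,7-enyne over the trisubstituted enoate and over plain alkyne reduction, and regioselective hydropalladation; both should be secured by the alkene–alkyne chelation that only the isopropenyl/alkyne pair can offer (hydropalladation is reversible, so the unproductive regioisomer returns), while free propargylic hydroxyls are not ionised under these conditions.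

Step 7
Reactants: 9 ethyl (2E,4S,5Z)-4-hydroxy-5-[(2R,4R)-2-hydroxy-2,6,6-trimethyl-4-(pivaloyloxy)cyclohexylidene]-3-methylpent-2-enoate
Product: 11 ethyl (E)-3-[(2R,6R,7aR)-4,4,7a-trimethyl-6-(pivaloyloxy)-2,4,5,6,7,7a-hexahydro-1-benzofuran-2-yl]but-2-enoate, via allylic mesylate 10 (not isolated)
Conditions: Ms2O (1.2 equiv), Et3N (2.5 equiv), THF, −20 °C; then NaH (3 equiv), 0 °C to rt; aq. NH4Cl
Reagents that add atoms: none
Why: Chloride-free sulfonylation should take only the secondary allylic hydroxyl, and the tertiary alkoxide then displaces the mesylate in a 5-exo-tet Williamson etherification with inversion, turning the (4S) carbinol into C2 (R) of the dihydrofuran, the electron-poor enoate disfavouring ionisation.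

Step 8
Reactants: 11 ethyl (E)-3-[(2R,6R,7aR)-4,4,7a-trimethyl-6-(pivaloyloxy)-2,4,5,6,7,7a-hexahydro-1-benzofuran-2-yl]but-2-enoate
Product: 12 (2R,6R,7aR)-2-[(E)-4-hydroxybut-2-en-2-yl]-4,4,7a-trimethyl-2,4,5,6,7,7a-hexahydro-1-benzofuran-6-ol
Conditions: i-Bu2AlH (6 equiv), CH2Cl2, −78 to −20 °C; aq. potassium sodium tartrate
Reagents that add atoms: none
Why: Hydride reduction with i-Bu2AlH should take the enoate 1,2 to the allylic alcohol and cleave the pivalate in the same operation.

Step 9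
Reactants: 12 (2R,6R,7aR)-2-[(E)-4-hydroxybut-2-en-2-yl]-4,4,7a-trimethyl-2,4,5,6,7,7a-hexahydro-1-benzofuran-6-ol
Product: 14 {(E)-3-[(2R,6R,7aR)-6-hydroxy-4,4,7a-trimethyl-2,4,5,6,7,7a-hexahydro-1-benzofuran-2-yl]but-2-en-1-yl}triphenylphosphonium bromide, via allylic bromide 13 (not isolated)
Conditions: NBS (1.1 equiv), Me2S (1.3 equiv), CH2Cl2, −30 to 0 °C; then PPh3 (1.5 equiv), rt
Reagents that add atoms: N-bromosuccinimide, BrN1C(=O)CCC1=O; triphenylphosphine, c1ccccc1P(c1ccccc1)c1ccccc1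
Why: Corey–Kim halogenation should convert only the primary allylic alcohol into the bromide under non-acidic conditions, and PPh3 then quaternises it by SN2.

Step 10
Reactants: 15 (2E,4E,6E)-2,7-dimethylocta-2,4,6-trienedial; 16 N-methoxy-N-methyl-2-(triphenyl-λ5-phosphanylidene)acetamide
Product: 17 (2E,4E,6E,8E)-N-methoxy-N,4,9-trimethyl-10-oxodeca-2,4,6,8-tetraenamide
Conditions: 15 (3 equiv), 16 (1 equiv), CH2Cl2, rt, dark; excess 15 recovered
Reagents that add atoms: none
Why: Wittig reaction of a stabilised ylide should be E-selective, and the excess of the symmetrical dialdehyde makes mono-olefination dominate.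

Step 11
Reactants: 14 {(E)-3-[(2R,6R,7aR)-6-hydroxy-4,4,7a-trimethyl-2,4,5,6,7,7a-hexahydro-1-benzofuran-2-yl]but-2-en-1-yl}triphenylphosphonium bromide; 17 (2E,4E,6E,8E)-N-methoxy-N,4,9-trimethyl-10-oxodeca-2,4,6,8-tetraenamide
Product: 18 (2E,4E,6E,8E,10E,12E)-13-[(2R,6R,7aR)-6-hydroxy-4,4,7a-trimethyl-2,4,5,6,7,7a-hexahydro-1-benzofuran-2-yl]-N-methoxy-N,4,9-trimethyltetradeca-2,4,6,8,10,12-hexaenamide
Conditions: NaOMe (1.2 equiv) added to 14 and 17, CH2Cl2/MeOH, 0 °C to rt, dark; then heptane, 80 °C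
Reagents that add atoms: none
Why: Wittig olefination of the allylic phosphonium ylide (which, unlike a phosphonate anion, should not expel the δ-alkoxy group) with the α-methyl enal forms the new disubstituted double bond, and heating should converge any Z isomer on the less hindered all-E polyene.

Step 12
Reactants: 18 (2E,4E,6E,8E,10E,12E)-13-[(2R,6R,7aR)-6-hydroxy-4,4,7a-trimethyl-2,4,5,6,7,7a-hexahydro-1-benzofuran-2-yl]-N-methoxy-N,4,9-trimethyltetradeca-2,4,6,8,10,12-hexaenamide
Product: 19 (2E,4E,6E,8E,10E,12E)-13-[(2R,6R,7aR)-6-hydroxy-4,4,7a-trimethyl-2,4,5,6,7,7a-hexahydro-1-benzofuran-2-yl]-4,9-dimethyltetradeca-2,4,6,8,10,12-hexaenal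
Conditions: i-Bu2AlH (3 equiv), THF, −78 °C; aq. potassium sodium tartrate
Reagents that add atoms: none
Why: Weinreb amide reduction should stop at the aldehyde because the chelated tetrahedral aluminium intermediate collapses only on work-up.

Step 13
Reactants: 19 (2E,4E,6E,8E,10E,12E)-13-[(2R,6R,7aR)-6-hydroxy-4,4,7a-trimethyl-2,4,5,6,7,7a-hexahydro-1-benzofuran-2-yl]-4,9-dimethyltetradeca-2,4,6,8,10,12-hexaenal; 20 2-(triphenyl-λ5-phosphanylidene)propanal
Product: 21 (2E,4E,6E,8E,10E,12E,14E)-15-[(2R,6R,7aR)-6-hydroxy-4,4,7a-trimethyl-2,4,5,6,7,7a-hexahydro-1-benzofuran-2-yl]-2,6,11-trimethylhexadeca-2,4,6,8,10,12,14-heptaenal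
Conditions: 20 (1.5 equiv), PhMe, 60 °C, dark
Reagents that add atoms: none
Why: Wittig reaction of the stabilised formyl ylide should give the (E)-2-methyl enal, and the α-methyl enal product reacts more slowly than the unsubstituted enal substrate, which limits double homologation.

**Compound list**

1 | 4-(trimethylsilyl)but-3-yn-2-one | CC(=O)C#C[Si](C)(C)C | starting material
2 | (R)-4-methyl-6-(trimethylsilyl)hex-1-en-5-yn-4-ol | C=CC[C@@](C)(O)C#C[Si](C)(C)C | intermediate
3 | (R)-3-hydroxy-3-methyl-5-(trimethylsilyl)pent-4-ynal | O=CC[C@@](C)(O)C#C[Si](C)(C)C | intermediate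
4 | (4R,6R)-2,6-dimethyl-8-(trimethylsilyl)oct-1-en-7-yne-4,6-diol | C=C(C)C[C@@H](O)C[C@@](C)(O)C#C[Si](C)(C)C | intermediate
5 | (4R,6R)-2,6-dimethyloct-1-en-7-yne-4,6-diol | C=C(C)C[C@@H](O)C[C@@](C)(O)C#C | intermediate
6 | (4R,6R)-6-hydroxy-2,6-dimethyloct-1-en-7-yn-4-yl pivalate | C=C(C)C[C@@H](OC(=O)C(C)(C)C)C[C@@](C)(O)C#C | intermediate
7 | ethyl (E)-3-methyl-4-oxobut-2-enoate | CCOC(=O)/C=C(\C)C=O | starting material
8 | ethyl (2E,4R,7R,9R)-4,7-dihydroxy-3,7,11-trimethyl-9-(pivaloyloxy)dodeca-2,11-dien-5-ynoate | C=C(C)C[C@@H](OC(=O)C(C)(C)C)C[C@@](C)(O)C#C[C@H](O)/C(C)=C/C(=O)OCC | intermediate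
9 | ethyl (2E,4S,5Z)-4-hydroxy-5-[(2R,4R)-2-hydroxy-2,6,6-trimethyl-4-(pivaloyloxy)cyclohexylidene]-3-methylpent-2-enoate | CCOC(=O)/C=C(\C)[C@@H](O)/C=C1/C(C)(C)C[C@@H](OC(=O)C(C)(C)C)C[C@@]1(C)O | intermediate
10 | ethyl (2E,4S,5Z)-5-[(2R,4R)-2-hydroxy-2,6,6-trimethyl-4-(pivaloyloxy)cyclohexylidene]-3-methyl-4-(methylsulfonyloxy)pent-2-enoate | CCOC(=O)/C=C(\C)[C@@H](OS(C)(=O)=O)/C=C1/C(C)(C)C[C@@H](OC(=O)C(C)(C)C)C[C@@]1(C)O | intermediate
11 | ethyl (E)-3-[(2R,6R,7aR)-4,4,7a-trimethyl-6-(pivaloyloxy)-2,4,5,6,7,7a-hexahydro-1-benzofuran-2-yl]but-2-enoate | CCOC(=O)/C=C(\C)[C@H]1C=C2C(C)(C)C[C@@H](OC(=O)C(C)(C)C)C[C@@]2(C)O1 | intermediate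
12 | (2R,6R,7aR)-2-[(E)-4-hydroxybut-2-en-2-yl]-4,4,7a-trimethyl-2,4,5,6,7,7a-hexahydro-1-benzofuran-6-ol | OC/C=C(\C)[C@H]1C=C2C(C)(C)C[C@@H](O)C[C@@]2(C)O1 | intermediate
13 | (2R,6R,7aR)-2-[(E)-4-bromobut-2-en-2-yl]-4,4,7a-trimethyl-2,4,5,6,7,7a-hexahydro-1-benzofuran-6-ol | BrC/C=C(\C)[C@H]1C=C2C(C)(C)C[C@@H](O)C[C@@]2(C)O1 | intermediate
14 | {(E)-3-[(2R,6R,7aR)-6-hydroxy-4,4,7a-trimethyl-2,4,5,6,7,7a-hexahydro-1-benzofuran-2-yl]but-2-en-1-yl}triphenylphosphonium bromide | [Br-].c1ccccc1[P+](c1ccccc1)(c1ccccc1)C/C=C(\C)[C@H]1C=C2C(C)(C)C[C@@H](O)C[C@@]2(C)O1 | intermediate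
15 | (2E,4E,6E)-2,7-dimethylocta-2,4,6-trienedial | O=C/C(C)=C/C=C/C=C(C)/C=O | starting material
16 | N-methoxy-N-methyl-2-(triphenyl-λ5-phosphanylidene)acetamide | CON(C)C(=O)C=P(c1ccccc1)(c1ccccc1)c1ccccc1 | starting material
17 | (2E,4E,6E,8E)-N-methoxy-N,4,9-trimethyl-10-oxodeca-2,4,6,8-tetraenamide | O=C/C(C)=C/C=C/C=C(C)/C=C/C(=O)N(C)OC | intermediate
18 | (2E,4E,6E,8E,10E,12E)-13-[(2R,6R,7aR)-6-hydroxy-4,4,7a-trimethyl-2,4,5,6,7,7a-hexahydro-1-benzofuran-2-yl]-N-methoxy-N,4,9-trimethyltetradeca-2,4,6,8,10,12-hexaenamide | CON(C)C(=O)/C=C/C(C)=C/C=C/C=C(C)/C=C/C=C(\C)[C@H]1C=C2C(C)(C)C[C@@H](O)C[C@@]2(C)O1 | intermediate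
19 | (2E,4E,6E,8E,10E,12E)-13-[(2R,6R,7aR)-6-hydroxy-4,4,7a-trimethyl-2,4,5,6,7,7a-hexahydro-1-benzofuran-2-yl]-4,9-dimethyltetradeca-2,4,6,8,10,12-hexaenal | O=C/C=C/C(C)=C/C=C/C=C(C)/C=C/C=C(\C)[C@H]1C=C2C(C)(C)C[C@@H](O)C[C@@]2(C)O1 | intermediate
20 | 2-(triphenyl-λ5-phosphanylidene)propanal | CC(C=O)=P(c1ccccc1)(c1ccccc1)c1ccccc1 | starting material
21 | (2E,4E,6E,8E,10E,12E,14E)-15-[(2R,6R,7aR)-6-hydroxy-4,4,7a-trimethyl-2,4,5,6,7,7a-hexahydro-1-benzofuran-2-yl]-2,6,11-trimethylhexadeca-2,4,6,8,10,12,14-heptaenal | C\C(C=O)=C/C=C/C(C)=C/C=C/C=C(C)/C=C/C=C(\C)[C@H]1C=C2C(C)(C)C[C@@H](O)C[C@@]2(C)O1 | target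

**Step count and risk**

Total step count: 13. Longest linear sequence: 12 steps (steps 1–9 and 11–13, from compound 1); step 10 makes the polyene partner.

The three steps most likely to fail:

1. Step 6. Migratory insertion of the congested vinylpalladium into the 1,1-disubstituted alkene may be too slow, so that plain semi-reduction of the alkyne or isomerisation of the isopropenyl group takes over. The fallback leaves the route at 6 and rejoins it at 9; it closes the ring by a radical conjugate addition and adds the carbinol carbon afterwards. Palladium-catalysed oxidative ethoxycarbonylation of the terminal alkyne of 6 (PdCl2, CuCl2, NaOAc, CO, EtOH) would give ethyl (4R,6R)-4-hydroxy-4,8-dimethyl-6-(pivaloyloxy)non-8-en-2-ynoate F1. Hydrogen-atom transfer to the isopropenyl group (Fe(acac)3, PhSiH3, EtOH, 60 °C) then generates the tertiary radical, which adds 6-exo-dig to the β-carbon of the ynoate (Giese-type cyclisation). The Z-hydroxy ester lactonises, the E isomer being funnelled to it by photoisomerisation, to (6R,7aR)-4,4,7a-trimethyl-2-oxo-2,4,5,6,7,7a-hexahydro-1-benzofuran-6-yl pivalate F2. One equivalent of i-Bu2AlH at −78 °C reduces the lactone to (6R,7aR)-2-hydroxy-4,4,7a-trimethyl-2,4,5,6,7,7a-hexahydro-1-benzofuran-6-yl pivalate F3. Its open Z-hydroxy enal form takes up the alkenylchromium reagent from ethyl (E)-3-iodobut-2-enoate in a Nozaki–Hiyama–Kishi reaction (CrCl2, NiCl2 cat., chiral sulfonamide ligand to control the new carbinol) and returns 9.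

2. Step 7. The allylic mesylate may ionise to an allyl cation before the alkoxide attacks, which erodes the configuration at C2, or the pivaloyl group may migrate to the tertiary alkoxide. The fallback sets out from 9 and rejoins at 11. Mitsunobu esterification (PPh3, DIAD, 4-nitrobenzoic acid, THF, 0 °C) inverts the carbinol to ethyl (2E,4R,5Z)-5-[(2R,4R)-2-hydroxy-2,6,6-trimethyl-4-(pivaloyloxy)cyclohexylidene]-3-methyl-4-(4-nitrobenzoyloxy)pent-2-enoate F4. Pd(PPh3)4 (5 mol%) and Et3N in THF then form the π-allyl complex of this γ-acyloxy enoate with inversion, and the tertiary hydroxyl attacks anti to palladium (Tsuji–Trost etherification, net retention). The two operations together should give 11 with the required overall inversion, without a free cation or a strong base.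

3. Step 5. Turnover or facial selectivity may be low because the zinc alkoxide of the free tertiary hydroxyl interferes with the dinuclear zinc catalyst. The fallback sets out from 6 and rejoins at 8. The dilithio derivative of 6 (LiN(SiMe3)2, 2.1 equiv, THF, −78 °C) adds to 7 without control to give ethyl (2E,4RS,7R,9R)-4,7-dihydroxy-3,7,11-trimethyl-9-(pivaloyloxy)dodeca-2,11-dien-5-ynoate F5. MnO2 in CH2Cl2 oxidises it to ethyl (2E,7R,9R)-7-hydroxy-3,7,11-trimethyl-4-oxo-9-(pivaloyloxy)dodeca-2,11-dien-5-ynoate F6. CBS reduction ((R)-2-methyl-CBS-oxazaborolidine, catecholborane, PhMe, −78 °C; alkynyl as the small group) then sets the (4R) carbinol of 8 under reagent control.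

Further compounds

F1 | step 6 | ethyl (4R,6R)-4-hydroxy-4,8-dimethyl-6-(pivaloyloxy)non-8-en-2-ynoate | C=C(C)C[C@@H](OC(=O)C(C)(C)C)C[C@@](C)(O)C#CC(=O)OCC
F2 | step 6 | (6R,7aR)-4,4,7a-trimethyl-2-oxo-2,4,5,6,7,7a-hexahydro-1-benzofuran-6-yl pivalate | O=C1C=C2C(C)(C)C[C@@H](OC(=O)C(C)(C)C)C[C@@]2(C)O1
F3 | step 6 | (6R,7aR)-2-hydroxy-4,4,7a-trimethyl-2,4,5,6,7,7a-hexahydro-1-benzofuran-6-yl pivalate (lactol, both C2 epimers) | OC1C=C2C(C)(C)C[C@@H](OC(=O)C(C)(C)C)C[C@@]2(C)O1
F4 | step 7 | ethyl (2E,4R,5Z)-5-[(2R,4R)-2-hydroxy-2,6,6-trimethyl-4-(pivaloyloxy)cyclohexylidene]-3-methyl-4-(4-nitrobenzoyloxy)pent-2-enoate | CCOC(=O)/C=C(\C)[C@H](OC(=O)c1ccc(cc1)[N+](=O)[O-])/C=C2/C(C)(C)C[C@@H](OC(=O)C(C)(C)C)C[C@@]2(C)O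
F5 | step 5 | ethyl (2E,4RS,7R,9R)-4,7-dihydroxy-3,7,11-trimethyl-9-(pivaloyloxy)dodeca-2,11-dien-5-ynoate | C=C(C)C[C@@H](OC(=O)C(C)(C)C)C[C@@](C)(O)C#CC(O)/C(C)=C/C(=O)OCC
F6 | step 5 | ethyl (2E,7R,9R)-7-hydroxy-3,7,11-trimethyl-4-oxo-9-(pivaloyloxy)dodeca-2,11-dien-5-ynoate | C=C(C)C[C@@H](OC(=O)C(C)(C)C)C[C@@](C)(O)C#CC(=O)/C(C)=C/C(=O)OCC
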